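**Retrosynthetic overview**
1. The last disconnection removes two aryl silyl ethers from the catechol. Triisopropylsilyl ethers are used in place of tert-butyldimethylsilyl ethers because they must outlast an aryllithium, acid methanolysis, DBU and hydroxide phase-transfer conditions.
2. The strategy rests on ring B (C1, C9, C5, C6, C7, C8). It is opened at C1–C8 and at C7–CH2(prenyl), so that C6–C7–C8 becomes a prenyl group on C5 of a dearomatised acylphloroglucinol (ring A: C1, C2, C3, C4, C5, C9). That prenyl group takes a second prenyl unit at C7 and closes from C8 onto the geranyl-bearing enol carbon C1.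
3. The C5 centre (geranyl, prenyl) of the precursor comes from enantioselective phase-transfer C-prenylation of the symmetric 3,5-digeranyl acylphloroglucinol; C5 then relays to C1 and C7.
4. The aroylphloroglucinol is built by ortho-lithiation of phloroglucinol tris-MOM ether, addition to silylated 3,4-dihydroxybenzaldehyde, oxidation and MOM removal, then double C-geranylation. A Lewis-acid Friedel–Crafts aroylation is avoided because it would not spare the silyl ethers.
5. Ring order: ring A is the phloroglucinol ring from the start; ring B is closed in the key step.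

Key step: step 8

Assumption: one of the two pseudoenantiomeric salts of step 7 is taken to favour the (6R) enantiomer of the dearomatised precursor; the sense of induction of each is not assigned in advance.

**Route**

Step 1
Reactants: 1 phloroglucinol
Product: 2 1,3,5-tris(methoxymethoxy)benzene
Conditions: NaH, MOMCl, DMF, 0 °C → rt
Reagents that add atoms: chloromethyl methyl ether (MOMCl), COCCl
Why: Williamson-type O-alkylation of the sodium phenoxides with the hard chloromethyl ether should give the tris-MOM ether, whose OMOM groups later direct the lithiation.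

Step 2
Reactants: 3 3,4-dihydroxybenzaldehyde
Product: 4 3,4-bis(triisopropylsilyloxy)benzaldehyde
Conditions: TIPSCl, imidazole, DMF, rt → 40 °C
Reagents that add atoms: triisopropylsilyl chloride (TIPSCl), CC(C)[Si](Cl)(C(C)C)C(C)C
Why: Imidazole-mediated silylation of both catechol hydroxyls should give the bis-silyl ether, and aryl triisopropylsilyl ethers tolerate the organolithium, acid and base of the later steps.

Step 3
Reactants: 2 1,3,5-tris(methoxymethoxy)benzene; 4 3,4-bis(triisopropylsilyloxy)benzaldehyde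
Product: 6 [3,4-bis(triisopropylsilyloxy)phenyl][2,4,6-tris(methoxymethoxy)phenyl]methanol (racemic), via 2,4,6-tris(methoxymethoxy)phenyllithium 5 (not isolated)
Conditions: 2, n-BuLi, THF, 0 °C; then 4, –78 °C → rt; H2O
Reagents that add atoms: none
Why: Directed ortho-metalation between two OMOM groups followed by 1,2-addition of the aryllithium to the aldehyde should give the diaryl carbinol, whose racemic carbinol centre is removed in step 4.

Step 4
Reactants: 6 [3,4-bis(triisopropylsilyloxy)phenyl][2,4,6-tris(methoxymethoxy)phenyl]methanol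
Product: 7 [3,4-bis(triisopropylsilyloxy)phenyl][2,4,6-tris(methoxymethoxy)phenyl]methanone
Conditions: Dess–Martin periodinane, NaHCO3, CH2Cl2, 0 °C → rt
Reagents that add atoms: none
Why: Dess–Martin oxidation of the hindered diaryl carbinol should give the benzophenone, with bicarbonate buffering to protect the acid-sensitive electron-rich benzhydrol and the MOM ethers.

Step 5
Reactants: 7 [3,4-bis(triisopropylsilyloxy)phenyl][2,4,6-tris(methoxymethoxy)phenyl]methanone
Product: 8 [3,4-bis(triisopropylsilyloxy)phenyl](2,4,6-trihydroxyphenyl)methanone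
Conditions: p-TsOH·H2O (cat.), MeOH/THF, 45 °C
Reagents that add atoms: none
Why: Acid-catalysed acetal exchange with methanol should remove the three MOM groups, while the aryl silyl ethers are much slower to cleave under acid and no acid-sensitive alkene is present yet.

Step 6
Reactants: 8 [3,4-bis(triisopropylsilyloxy)phenyl](2,4,6-trihydroxyphenyl)methanone; 9 geranyl bromide
Product: 11 [3,4-bis(triisopropylsilyloxy)phenyl]{3,5-bis[(2E)-3,7-dimethylocta-2,6-dien-1-yl]-2,4,6-trihydroxyphenyl}methanone, via mono-C-geranyl ketone 10 (not isolated)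
Conditions: 9 (2.1 equiv), DBU, THF, 0 °C → rt
Reagents that add atoms: geranyl bromide (9), CC(C)=CCC/C(C)=C/CBr
Why: Base-mediated C-alkylation of the hydrogen-bonded acylphloroglucinol phenoxide at its two free ring carbons (SN2 on the primary allylic bromide, E geometry kept) should give the symmetric 3,5-digeranyl ketone, with the stoichiometry stopping the reaction before dearomatisation.

Step 7
Reactants: 11 3,5-digeranyl ketone; 12 prenyl bromide
Product: 13 (6R)-4-[3,4-bis(triisopropylsilyloxy)benzoyl]-2,6-bis[(2E)-3,7-dimethylocta-2,6-dien-1-yl]-3,5-dihydroxy-6-(3-methylbut-2-en-1-yl)cyclohexa-2,4-dien-1-one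
Conditions: 12 (1.1 equiv), O-allyl-N-(9-anthracenylmethyl)cinchoninium or -cinchonidinium bromide (10 mol %, the pseudoenantiomer that delivers the 6R configuration), CsOH·H2O, toluene/CH2Cl2, –50 °C; then aq. citric acid
Reagents that add atoms: prenyl bromide (12), CC(C)=CCBr
Why: Asymmetric phase-transfer alkylative dearomatisation should prenylate one geranyl-bearing ring carbon of the cesium phenoxide, and since attack on one face of one such carbon equals attack on the opposite face of its mirror-related partner, the face selection of the chiral ammonium ion pair sets the C5 centre.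

Step 8
Reactants: 13 (6R)-dearomatised C5-geranyl-C5-prenyl acylphloroglucinol bis-silyl ether; 12 prenyl bromide
Product: 14 (1S,5S,7R)-3-[3,4-bis(triisopropylsilyloxy)benzoyl]-1,5-bis[(2E)-3,7-dimethylocta-2,6-dien-1-yl]-4-hydroxy-8,8-dimethyl-7-(3-methylbut-2-en-1-yl)bicyclo[3.3.1]non-3-ene-2,9-dione (C7 prenyl exo, equatorial on chair ring B)
Conditions: 12 (1.5 equiv), AgOTf (1.4 equiv), CH2Cl2, –78 °C; then added slowly to 13, 2,6-di-tert-butyl-4-methylpyridine, CH2Cl2, –78 → –40 °C, dark, high dilution
Reagents that add atoms: prenyl bromide (12), CC(C)=CCBr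
Why: Proposed new method: AgOTf abstracts bromide from 12 to give a prenyl cation–triflate pair that adds to C7, the less substituted carbon of the C5 prenyl alkene of 13, while the enol carbon C1 (α-carbon of the C9/C2 vinylogous acid) attacks the developing tertiary C8 cation and the hindered pyridine takes up the released proton; the closest known reaction types are iodonium-induced carbocyclisation of C5-prenyl dearomatised acylphloroglucinols, acid-mediated capture of a C8 cation by C1, and allyl-cation-initiated polyene cyclisation terminated by a β-dicarbonyl enol. Ring B closes in a 6-endo-trig mode through a chair in which C5, C6, C7, C8, C1 and C9 take up the bicyclo[3.3.1]nonane geometry. C1 is fixed by C5, because the C1–C8 bond can only form on the face of ring A that carries the prenyl group, and C7 is set by anti addition of the prenyl cation and C1 across C7=C8 in that chair, which places the new prenyl group equatorial (exo). The step needs the cation to choose the C5 prenyl alkene over the four geranyl alkenes, C1 rather than C3 or an enol oxygen to capture the C8 cation, and addition to the alkene rather than direct prenylation of the enol. The substrate favours C1 over C3 (C3 is the acyl-bearing carbon of the hydrogen-bonded β-triketone and is far less nucleophilic) and favours the two C5-bound alkenes through participation of C1 in a six-membered transition state, but it gives only a small steric bias for the prenyl over the proximal geranyl alkene on C5 and none against oxygen capture, so the risk of the route sits here.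

Step 9
Reactants: 14 bis-silyl ether of the target
Product: 15 (1S,5S,7R)-3-(3,4-dihydroxybenzoyl)-1,5-bis[(2E)-3,7-dimethylocta-2,6-dien-1-yl]-4-hydroxy-8,8-dimethyl-7-(3-methylbut-2-en-1-yl)bicyclo[3.3.1]non-3-ene-2,9-dione (CNP0178719.1)
Conditions: TBAF, AcOH, THF, 0 °C
Reagents that add atoms: none
Why: Fluoride-mediated desilylation of the two aryl silyl ethers, buffered with acetic acid to keep the liberated catechol and the vinylogous acid from base-promoted oxidation, should give the target without touching the three stereocentres.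

**Compound list**
1 | phloroglucinol | Oc1cc(O)cc(O)c1 | starting material
2 | 1,3,5-tris(methoxymethoxy)benzene | COCOc1cc(OCOC)cc(OCOC)c1 | intermediate
3 | 3,4-dihydroxybenzaldehyde | O=Cc1ccc(O)c(O)c1 | starting material
4 | 3,4-bis(triisopropylsilyloxy)benzaldehyde | O=Cc1ccc(O[Si](C(C)C)(C(C)C)C(C)C)c(O[Si](C(C)C)(C(C)C)C(C)C)c1 | intermediate
5 | 2,4,6-tris(methoxymethoxy)phenyllithium | [Li]c1c(OCOC)cc(OCOC)cc1OCOC | intermediate
6 | [3,4-bis(triisopropylsilyloxy)phenyl][2,4,6-tris(methoxymethoxy)phenyl]methanol (racemic) | OC(c1ccc(O[Si](C(C)C)(C(C)C)C(C)C)c(O[Si](C(C)C)(C(C)C)C(C)C)c1)c1c(OCOC)cc(OCOC)cc1OCOC | intermediate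
7 | [3,4-bis(triisopropylsilyloxy)phenyl][2,4,6-tris(methoxymethoxy)phenyl]methanone | O=C(c1ccc(O[Si](C(C)C)(C(C)C)C(C)C)c(O[Si](C(C)C)(C(C)C)C(C)C)c1)c1c(OCOC)cc(OCOC)cc1OCOC | intermediate
8 | [3,4-bis(triisopropylsilyloxy)phenyl](2,4,6-trihydroxyphenyl)methanone | O=C(c1ccc(O[Si](C(C)C)(C(C)C)C(C)C)c(O[Si](C(C)C)(C(C)C)C(C)C)c1)c1c(O)cc(O)cc1O | intermediate
9 | geranyl bromide, (2E)-1-bromo-3,7-dimethylocta-2,6-diene | CC(C)=CCC/C(C)=C/CBr | starting material
10 | [3,4-bis(triisopropylsilyloxy)phenyl]{3-[(2E)-3,7-dimethylocta-2,6-dien-1-yl]-2,4,6-trihydroxyphenyl}methanone | O=C(c1ccc(O[Si](C(C)C)(C(C)C)C(C)C)c(O[Si](C(C)C)(C(C)C)C(C)C)c1)c1c(O)cc(O)c(C/C=C(\C)CCC=C(C)C)c1O | intermediate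
11 | [3,4-bis(triisopropylsilyloxy)phenyl]{3,5-bis[(2E)-3,7-dimethylocta-2,6-dien-1-yl]-2,4,6-trihydroxyphenyl}methanone | O=C(c1ccc(O[Si](C(C)C)(C(C)C)C(C)C)c(O[Si](C(C)C)(C(C)C)C(C)C)c1)c1c(O)c(C/C=C(\C)CCC=C(C)C)c(O)c(C/C=C(\C)CCC=C(C)C)c1O | intermediate
12 | prenyl bromide, 1-bromo-3-methylbut-2-ene | CC(C)=CCBr | starting material
13 | (6R)-4-[3,4-bis(triisopropylsilyloxy)benzoyl]-2,6-bis[(2E)-3,7-dimethylocta-2,6-dien-1-yl]-3,5-dihydroxy-6-(3-methylbut-2-en-1-yl)cyclohexa-2,4-dien-1-one | CC(C)=CCC/C(C)=C/C[C@@]1(CC=C(C)C)C(=O)C(C/C=C(\C)CCC=C(C)C)=C(O)C(C(=O)c2ccc(O[Si](C(C)C)(C(C)C)C(C)C)c(O[Si](C(C)C)(C(C)C)C(C)C)c2)=C1O | intermediate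
14 | (1S,5S,7R)-3-[3,4-bis(triisopropylsilyloxy)benzoyl]-1,5-bis[(2E)-3,7-dimethylocta-2,6-dien-1-yl]-4-hydroxy-8,8-dimethyl-7-(3-methylbut-2-en-1-yl)bicyclo[3.3.1]non-3-ene-2,9-dione | CC(C)=CCC/C(C)=C/C[C@]12C[C@@H](CC=C(C)C)C(C)(C)[C@](C/C=C(\C)CCC=C(C)C)(C(=O)C(C(=O)c3ccc(O[Si](C(C)C)(C(C)C)C(C)C)c(O[Si](C(C)C)(C(C)C)C(C)C)c3)=C1O)C2=O | intermediate
15 | (1S,5S,7R)-3-(3,4-dihydroxybenzoyl)-1,5-bis[(2E)-3,7-dimethylocta-2,6-dien-1-yl]-4-hydroxy-8,8-dimethyl-7-(3-methylbut-2-en-1-yl)bicyclo[3.3.1]non-3-ene-2,9-dione | CC(C)=CCC/C(C)=C/C[C@]12C[C@@H](CC=C(C)C)C(C)(C)[C@](C/C=C(\C)CCC=C(C)C)(C(=O)C(C(=O)c3ccc(O)c(O)c3)=C1O)C2=O | target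

Total step count: 9
Longest linear sequence: 8 steps (steps 1 and 3–9 from phloroglucinol, or steps 2–9 from 3,4-dihydroxybenzaldehyde)

**Steps most likely to fail**

1. Step 8 (carries the label "Proposed new method:").
 - What may go wrong: the prenyl cation may add to a geranyl alkene, in particular the proximal alkene of the C5 geranyl group, which would close ring B through the wrong chain. The C8 cation may be captured by an enol oxygen to give a pyran. The vinylogous acid may be prenylated directly at oxygen or at C1. Adventitious acid may start proton-initiated cyclisations.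
 - Fallback with known chemistry, from 13 back to 14: iodonium-induced carbocyclisation of 13 (I2, KI, KHCO3, THF/H2O, 0 °C) should close ring B through C1 with iodine at C7 and give the 7-exo-iodo bicycle F1. Keck radical allylation (allyltributylstannane, AIBN, toluene, 80 °C) should replace iodine by allyl from the open exo face and give the 7-exo-allyl bicycle F2. Cross-metathesis with 2-methyl-2-butene (second-generation Grubbs catalyst, CH2Cl2, 40 °C) should turn the allyl group into the prenyl group and rejoin the route at 14.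
 - Limits of the fallback: the iodonium ion forms reversibly, so alkenes with no carbon nucleophile in reach are released unchanged, but the proximal alkene of the C5 geranyl group still competes. The metathesis must be stopped before the trisubstituted geranyl alkenes are cut.

2. Step 7.
 - What may go wrong: poor facial discrimination at the geranyl-bearing ring carbon, O-prenylation, or a second alkylation at the other geranyl carbon.
 - Fallback, from 11 back to 13: prenylation without the chiral salt (12, LiHMDS, THF, –78 → 0 °C) should give the racemic dearomatised triketone F3. This is resolved by preparative supercritical-fluid chromatography on a polysaccharide chiral stationary phase into 13 and its (6S) enantiomer F4, which is discarded.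

3. Step 6.
 - What may go wrong: O-geranylation, an incomplete second alkylation, or a third, dearomatising geranylation.
 - Fallback, from 2 back to 11: lithiation of 2 to 5 and alkylation with 9 (cat. CuBr·SMe2, THF, –78 → 0 °C) should give 2-geranyl-1,3,5-tris(methoxymethoxy)benzene F5. A second lithiation between two OMOM groups gives the 4-lithio derivative F6, which is alkylated with 9 to the 2,4-digeranyl arene F7. A third lithiation at the last ring position gives the aryllithium F8, which adds to 4 to give the digeranyl diaryl carbinol F9. Dess–Martin oxidation gives the digeranyl tris-MOM ketone F10, and mild acid methanolysis of the MOM ethers (p-TsOH, MeOH, rt) rejoins the route at 11.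

**Further compounds**
F1 | step 8 | bis-silyl 7-exo-iodo-1,5-digeranyl-4-hydroxy-8,8-dimethylbicyclo[3.3.1]non-3-ene-2,9-dione (3-aroyl) | CC(C)=CCC/C(C)=C/C[C@]12C[C@@H](I)C(C)(C)[C@](C/C=C(\C)CCC=C(C)C)(C(=O)C(C(=O)c3ccc(O[Si](C(C)C)(C(C)C)C(C)C)c(O[Si](C(C)C)(C(C)C)C(C)C)c3)=C1O)C2=O
F2 | step 8 | bis-silyl 7-exo-allyl analogue of 14 | CC(C)=CCC/C(C)=C/C[C@]12C[C@@H](CC=C)C(C)(C)[C@](C/C=C(\C)CCC=C(C)C)(C(=O)C(C(=O)c3ccc(O[Si](C(C)C)(C(C)C)C(C)C)c(O[Si](C(C)C)(C(C)C)C(C)C)c3)=C1O)C2=O
F3 | step 7 | racemic 13 | CC(C)=CCC/C(C)=C/CC1(CC=C(C)C)C(=O)C(C/C=C(\C)CCC=C(C)C)=C(O)C(C(=O)c2ccc(O[Si](C(C)C)(C(C)C)C(C)C)c(O[Si](C(C)C)(C(C)C)C(C)C)c2)=C1O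
F4 | step 7 | (6S) enantiomer of 13 | CC(C)=CCC/C(C)=C/C[C@]1(CC=C(C)C)C(=O)C(C/C=C(\C)CCC=C(C)C)=C(O)C(C(=O)c2ccc(O[Si](C(C)C)(C(C)C)C(C)C)c(O[Si](C(C)C)(C(C)C)C(C)C)c2)=C1O
F5 | step 6 | 2-[(2E)-3,7-dimethylocta-2,6-dien-1-yl]-1,3,5-tris(methoxymethoxy)benzene | COCOc1cc(OCOC)c(C/C=C(\C)CCC=C(C)C)c(OCOC)c1
F6 | step 6 | 3-geranyl-2,4,6-tris(methoxymethoxy)phenyllithium | [Li]c1c(OCOC)cc(OCOC)c(C/C=C(\C)CCC=C(C)C)c1OCOC
F7 | step 6 | 2,4-bis[(2E)-3,7-dimethylocta-2,6-dien-1-yl]-1,3,5-tris(methoxymethoxy)benzene | COCOc1cc(OCOC)c(C/C=C(\C)CCC=C(C)C)c(OCOC)c1C/C=C(\C)CCC=C(C)C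
F8 | step 6 | 3,5-digeranyl-2,4,6-tris(methoxymethoxy)phenyllithium | [Li]c1c(OCOC)c(C/C=C(\C)CCC=C(C)C)c(OCOC)c(C/C=C(\C)CCC=C(C)C)c1OCOC
F9 | step 6 | [3,4-bis(triisopropylsilyloxy)phenyl][3,5-digeranyl-2,4,6-tris(methoxymethoxy)phenyl]methanol (racemic) | OC(c1ccc(O[Si](C(C)C)(C(C)C)C(C)C)c(O[Si](C(C)C)(C(C)C)C(C)C)c1)c1c(OCOC)c(C/C=C(\C)CCC=C(C)C)c(OCOC)c(C/C=C(\C)CCC=C(C)C)c1OCOC
F10 | step 6 | [3,4-bis(triisopropylsilyloxy)phenyl][3,5-digeranyl-2,4,6-tris(methoxymethoxy)phenyl]methanone | O=C(c1ccc(O[Si](C(C)C)(C(C)C)C(C)C)c(O[Si](C(C)C)(C(C)C)C(C)C)c1)c1c(OCOC)c(C/C=C(\C)CCC=C(C)C)c(OCOC)c(C/C=C(\C)CCC=C(C)C)c1OCOC
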